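I book every flask in one unit, the Q budget: equivalents of Q charged per E charged. The recipe below has 3.00.

| flask | E | Q | temperature | remark | time |
|---|---|---|---|---|---|
| teal | 0.070 M | 0.15 M | 2 °C | run made earlier |  |
| ochre | 0.11 M | 0.15 M | 19 °C | run made earlier |  |
| amber | 0.050 M | 0.22 M | 2 °C | run made earlier |  |
| west | 0.050 M | 0.150 M | 25 °C |  | 12 d |
| south | 0.050 M | 0.150 M | −5 °C |  | 12 d |
| south-east | 0.050 M | 0.150 M | 10 °C |  | 12 d |

| run | time / d | Z / % | E / % |
|---|---|---|---|
| teal | 4.00 | 3.4 | 28.5 |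
| teal | 10.0 | 13.9 | 11.0 |
| teal | 20.0 | 27.7 | 4.4 |
| teal | 30.0 | 33.7 | 1.2 |
| ochre | 0.833 | 4.9 | 23.6 |
| ochre | 1.67 | 12.3 | 11.1 |
| ochre | 4.00 | 19.4 | 5.6 |
| ochre | 10.0 | 24.1 | 3.9 |
| amber | 8.00 | 31.8 | 7.7 |
| amber | 15.0 | 45.6 | 0 |
| amber | 25.0 | 54.6 | 0.4 |
| amber | 30.0 | 51.3 | 0.3 |

(standard deviation of a reading: 1 percentage point)



- the best flask by amount of Z, in percent of the E charged; "all alike" if 1.5 percentage points covers them all (west / south / south-east / all alike)
- amount of Z at the end, in percent of the E charged, west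
- amount of Z at the end, in percent of the E charged, south
- amount of Z at the end, in percent of the E charged, south-east

Can the budget pay for Z? Each Z takes 3 Q, so the budget of west, south and south-east can pay for a fraction 1.00 of their E as Z.

Does E all go to Z? In amber, with a budget of 4.40, the reading at 25.0 d shows Z 54.6% and E 0.4%, so by these scattered readings about 45.0% of the E is in neither. Held at that Z reading, which comes from a larger budget, the recipe's budget keeps 1.36 equivalents outside Z.

Can that spare Q reach Z? Amber's Z reading drops 3.3 percentage points by 30.0 d, against a scatter of 1 point per reading: a hint, not proof. Teal at 2 °C and ochre at 19 °C reach about the same E reading at 10.0 d and 1.67 d, a factor of 5.99, though their charges differ. West runs hotter and longer than ochre's last reading, so I hold west as the flask at risk of being past its top.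

The forecast, unlike my caution on west, ranks west first, with west 43%, south 8% and south-east 39%, and says “the plateau should be about 44%”.

The flasks give west 34.7%, south 7.83% and south-east 43.1%, so south-east leads, and west stands 8.3 points under the forecast.

    E + Q → G (k = 0.713 M⁻¹ h⁻¹, Ea = 66.0 kJ mol⁻¹)
    Q + G → X (k = 0.939 M⁻¹ h⁻¹, Ea = 71.0 kJ mol⁻¹)
    Q + X → Z (k = 0.582 M⁻¹ h⁻¹, Ea = 74.0 kJ mol⁻¹)
    2 E → J (k = 0.497 M⁻¹ h⁻¹, Ea = 65.0 kJ mol⁻¹)
    Q + Z → D (k = 0.153 M⁻¹ h⁻¹, Ea = 83.0 kJ mol⁻¹)
    (constants at 25 °C)

In west, 2.77 of the 3.00 equivalents are spent at 12.0 d, and D, at 4 Q each, holds 1.68 of them; from 6.00 d Z falls from 41.9% to 34.7% while D climbs from 29.0% to 42.0%. A neighbour like south-east, with Q cut to a budget of 0.740, makes Q the limiting reagent for Z by this count and can pay for at most 24.7% of its E as Z. At 12.0 d that neighbour gives Z 3.63%, with G 18.7%, X 13.4%, Q still at 23% of its own charge, and J 51.0% against south-east's 20.6%.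

(The earlier runs and the new flask stem from a simulated flask with made-up constants; noise was put on by code.)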